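Readings and results are calculated with made-up constants; noise was put on by code.

Late in a run I ask what became of the substrate that has gone. Each molecule met a fork and ended as product or as something else. Here is the flask, with its earlier runs and questions.

the same everywhere: gas phase 150 mM (held)

|  | substrate | free catalyst | remark | time |
|---|---|---|---|---|
| spring | 0.25 M | 0.2 mol% | run made earlier |  |
| autumn | 0.57 M | 0.2 mol% | run made earlier |  |
| noon | 0.38 M | 0.1 mol% | run made earlier |  |
| flask | 0.38 M | 0.2 mol% |  | 10 d |

- spring (time / d: product / %, substrate / %): 0.625: 8.0, 67.2; 1.04: 13.7, 53.6; 1.67: 19.5, 40.1; 2.50: 25.1, 28.5; 3.00: 27.5, 24.8; 5.00: 31.7, 15.2; 8.00: 36.1, 9.8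
- autumn (time / d: product / %, substrate / %): 1.25: 22.5, 26.4; 2.50: 32.8, 12.0; 3.00: 34.5, 9.4; 5.00: 38.1, 4.2; 6.00: 38.8, 3.3; 8.00: 40.1, 2.1
- noon (time / d: product / %, substrate / %): 0.625: 5.8, 61.2; 1.25: 11.0, 41.6; 2.50: 17.0, 24.6; 4.00: 20.8, 15.5; 8.00: 23.6, 8.7

(readings scatter by 0.3 percentage points)

- at the start none of the gas phase is in solution

* product at 10 d, in percent of the substrate charged
* the change that raises the amount of product at 10 d, in percent of the substrate charged most ("none" if none brings more than 2 percentage points) (Friday's / Sunday's / Monday's / none)
* amount of product at 10 d, in percent of the substrate charged, after Monday's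

- Friday's: doubling the amount of free catalyst, all else as stated
- Sunday's: doubling the transfer coefficient of the gas phase, all else as stated
- Monday's: doubling the saturation concentration of gas phase, all else as stated

I carry one quantity, the fork odds, a cumulative selectivity factor: product divided by the rest of the substrate gone, both as fractions of the charge. The last autumn reading gives 0.694.

My bench rule says that, with the gas phase held and late in a run, the odds follow the catalyst loading. The last spring reading gives 0.667 and the last noon reading 0.349, with 9.8% and 8.7% of the substrate left. Their ratio reads 1.91, and the ratio of the loadings is 2.00. Those two runs also differ in charge. So I look at spring and autumn, which share a loading: the autumn charge is 2.28 times the spring charge, and the autumn reading with 9.4% left gives odds of 0.615 against the spring 0.667.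

The rule has a border. The first spring reading gives odds of 0.323, about half of the last. So I compare runs at like fractions left, not points along one run.

The flask has the autumn loading, so I keep those odds. I scale the substrate left roughly inversely with charge times time, which gives 2.52%. My product is then 39.9%. Doubled odds give 56.7% for Friday's. The spring, autumn and noon runs stand at 150 mM, 150 mM and 150 mM of gas phase, so the gas is untried; the loading is tried, so I pick Friday's.

The forecast says 39% for the flask and 54% after Monday's. It names Monday's as the best change, on the ground that “Monday's avoids the extra gas depletion”. We part on the best change.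

The flask gives 39.7% with 4.0% of the substrate left, so its fork odds are 0.705. The best change is Friday's, which gains 16 percentage points; Monday's gains 11 points and reaches 51.1%, and Sunday's gains 2.5 points.

    gas phase ⇌ dissolved gas, rate k1*(csat - [dissolved gas]) (kL = 4.70 × 10⁻⁵ /s)
    substrate + dissolved gas + free catalyst → free catalyst + product (k = 0.0430 /M²/s)
    dissolved gas + free catalyst → spent catalyst (k = 1.60 × 10⁻⁵ /M/s)
    2 substrate → homo dimer (k = 1.30 × 10⁻⁵ /M/s)

Half the turnover of the homo dimer step is done by 0.501 d, earlier than the product step's 1.25 d. At 1.00 d the flask holds 40.0% homo dimer, counted as the substrate it took, against 16.6% product.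

For the neighbour flask with 0.5 mol% of free catalyst, my odds scale to 1.73, a share of 63.4% of the substrate gone. The computed neighbour flask gives 60.0% product at 10.0 d, with 0.52% of the substrate left.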